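## Analysis of the target

Atom labels used throughout: ring carbons C5 (bears the side chain), C6 (CH2), C7 (bears the ester oxygen O7), C8 (bears CH3) and C9 (bears the hydroxymethyl group C1/O1); side-chain carbon C4 bears C3/O3 (acylated) and C11/O11 (free).

The target 39 is a single cyclopentane with four contiguous ring stereocentres, C5 (R), C9 (S), C8 (R) and C7 (R). Every neighbouring pair of substituents is trans: the C4 side chain and the C8 methyl lie on one face, C1 and O7 on the other. A fifth stereocentre, C4 (S), lies outside the ring and exists only because one of its two hydroxymethyl arms (C3/O3) is acylated and the other (C11/O11) is free. O3 and O7 carry the same acyl group, (3S,4E)-4-formyl-3-(2-oxoethyl)hex-4-enoyl, so the molecule holds seven stereocentres, two E-enals and four aldehydes. The sensitive points are the aldehydes, the free primary alcohols beside them, and the 1,3-relation of the O3 ester to the free O11 hydroxyl: an acyl shift across it would amount to epimerisation at C4. The synthesis is hard for three reasons: a hindered hydride delivers O7 on the wrong face of the all-trans ring, two constitutionally identical arms at C4 must be told apart, and O3/O7 must be distinguished from O1/O11 before two polyfunctional acyl groups are attached. The strategy rests on the pair C7/C8. A ring carbon bearing oxygen next to a ring carbon bearing a one-carbon branch is the imprint of a 2-methylidenecyclopentanone, which a 1-ethynylcyclobutanol gives when its C7–C9 ring bond migrates onto the alkyne.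

## Retrosynthetic reasoning

**39 from 38.** The four aldehydes and the two primary alcohols are unmasked last. In 38 every aldehyde is an acetal and O1/O11 are silyl ethers, so one mild acidic hydrolysis removes all six groups and nothing else has to be done in the presence of free aldehydes or the migration-prone O3 ester/O11 alcohol pair.

**38 from 26 and 37.** The two ester C–O bonds are cut. Both acyl groups are the same, so one double esterification of diol 26 (O3 and O7 free) with two equivalents of acid 37 suffices. The stereocentre of 37 is β to the carboxyl and cannot epimerise on activation.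

**37 from 32 and 35.** In the acid the bond between the stereocentre and the alkenyl carbon is cut, which leads to enoate 35 and alkenylboronate 32 for a rhodium-catalysed asymmetric conjugate addition, followed by saponification of 36. Boronate 32 comes from crotonaldehyde 27 through bromoenal 29 and its acetal 30; the bromine marks the carbon that becomes the nucleophile and fixes the E geometry. Enoate 35 comes from acrylate 33 and alkene 34 by cross-metathesis.

**26 back to 20.** Two things have to be achieved: O3 must be told from O11, and O3/O7 from O1/O11. Both are solved by raising C1 to the aldehyde level (20) and letting it form a six-membered cyclic methyl acetal with one arm (21). Because C5 and C9 are trans, the new ring is a trans-fused chair. Under equilibrating conditions the arm that stays outside the ring sits equatorial, and that arm is C3, the one acylated in 39. A bicyclic acetal that uses both arms is geometrically impossible on a trans-fused ring. The free O3 is then capped (22), the acetal is opened and reduced (24), O1/O11 are silylated (25) and the two temporary esters are removed together (26).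

**20 back to 16.** The aldehyde comes from benzyl ether 18 by hydrogenolysis and oxidation (19, 20). The C7 oxygen is trans to the C8 methyl, the arrangement a bulky hydride does not give. The ketone 16 is therefore reduced to the cis alcohol 17 with high selectivity, and the centre is inverted once by a Mitsunobu reaction; the benzoate 18 so formed also protects O7 through the next seven steps.

**16 from 14.** The C8 methyl is cut back to an exocyclic methylidene. C8 is α to the ketone, so its configuration need not be controlled in the reduction: equilibration gives the trans arrangement.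

**14 from 13 (key disconnection).** The C8–C9 bond is cut and C7–C9 restored, which contracts the cyclopentanone to a 1-ethynylcyclobutanol. One skeletal bond and the five-membered ring are gained. The forward reaction must move C9 rather than C6, keep the configuration of C9, and leave the methylidene ketone unisomerised.

**13 from 11 and 12.** The carbinol is cut to cyclobutanone 11 and ethynyl Grignard reagent 12. The configuration of the carbinol carbon is irrelevant, because that centre becomes the ketone.

**11 from 7 and 3.** The four-membered ring is cut across C7–C6 and C9–C5, a (2+2) disconnection to the keteniminium salt of amide 7 and the terminal alkene 3. The polarity of the two partners fixes the regiochemistry. The C2-symmetric amine 5 in the amide sets C5. C9 is α to the ketone and is equilibrated to trans.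

**3 and 7 from commercial materials.** Alkene 3 comes from alcohol 1 by oxidation (2) and methylenation. Amide 7 comes from acid 4 and amine 5. The side chain with both C4 arms, protected as one acetonide, thus arrives with the alkene.

## Alternatives that were turned down

**Alternative 1: two-directional asymmetric alkenylation at the very end.**
- Disconnection: the two C–C bonds between each acyl stereocentre and its alkenyl carbon, on a core that carries two achiral (E)-5,5-dimethoxypent-2-enoate esters (A1).
- Forward key step: double rhodium-catalysed conjugate addition of boronate 32 under a chiral diene ligand, giving the fully protected target A2 in one operation.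
- For it: no chiral acid has to be made and stored, both remote stereocentres come from the catalyst, and the end-game is as convergent as possible. On the side chains it is two or three steps shorter than the chosen route and is the stronger plan on that point.
- Against it: it says nothing about the core. A1 is simply diol 26 acylated, so the five core stereocentres and the O3/O11 problem still need their own solution. The two enoates sit in different environments (a primary ester and a hindered secondary ester next to the C8 methyl), so the catalyst must override the substrate twice. Any shortfall appears as diastereomers of a large, non-crystalline molecule, not as an ee that can be upgraded. The hindered α-branched alkenyl nucleophile must also be driven to double addition in aqueous base beside two esters.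
- Comparison: the chosen route makes the same bond on the small enoate 35, where the outcome can be checked and purified before coupling, and spends its key step on the ring, which Alternative 1 leaves open.

**Alternative 2: acetal-tethered Pauson–Khand reaction.**
- Disconnection: C9–C5, C6–C7 and C7–C8, with C1 tied to O11 as a mixed acetal, leading to enyne A3.
- Forward key step: cobalt-mediated cyclocarbonylation of A3 closes the cyclopentenone and the six-membered acetal ring at once and gives bicyclic enone A4.
- For it: all ring carbons, the C7 ketone and the C8 methyl are in place after one step. C4 comes from a chiral building block, and O11 is already distinguished from O3. On the C4 problem it is stronger than the chosen route, which relies on a thermodynamic preference.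
- Against it: in A4 the double bond is C8=C9 and tetrasubstituted, so C9 is not a stereocentre. C9 is not epimerisable later and must be set trans to C5 by reducing that alkene. Addition of hydrogen from the open face of such a bicycle gives the cis ring fusion, and a dissolving-metal reduction has no secure preference in a five/six system. The enyne is of the 1,7 type and closes a six-membered ring, the slower mode, and control of C5 by C4 through the flexible tether is uncertain.
- Comparison: the chosen route fixes the trans C5/C9 relation by equilibration at the cyclobutanone stage and carries it through a stereoretentive shift. It gives up the early C4 control of Alternative 2 and offers a secure ring configuration in its place.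

**Alternative 3: three-component coupling on a chiral silyloxycyclopentenone.**
- Disconnection: C9–C1 and C8–CH3 on enone A5.
- Forward key step: copper-catalysed conjugate addition of the silylmethyl Grignard reagent A6 anti to the silyloxy group, then methylation of the enolate anti to the new substituent, giving the all-trans ketone A7.
- For it: the absolute configuration comes from a building block of known sense, not from an auxiliary-controlled cycloaddition, and the trans,trans triad with the C8 methyl is set directly. On both points it is stronger than the chosen route.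
- Against it: the silyloxy-bearing carbon of A7 is C5, which in the target carries carbon. The oxygen must be eliminated and the whole C4 unit introduced by a second conjugate addition, and the C4 differentiation is not addressed. The enolate formed after the first addition can equilibrate and expel the β-silyloxy group before it is methylated. The silylmethyl group still needs a Tamao oxidation, and C7 needs the same inversion as in the chosen route.
- Comparison: the chosen route brings in C4 with both arms in the alkene 3 and makes C5–C9 and C5–C4 part of the first ring. Alternative 3 reaches a comparable ketone only after several more steps.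

Key step: step 6

Assumption 1: the facial sense of the keteniminium cycloaddition (step 4) is assigned from a steric model of the C2-symmetric iminium; if C5 forms with the opposite configuration, the (2S,5S)-amine is used in step 3 and nothing else changes.

Assumption 2: (R)-BINAP in step 21 is chosen on the premise that the enoate binds rhodium through the same enantioface as simple enones do; if the sense is reversed for this substrate, (S)-BINAP is used.

## Steps

Step 1
Reactants: 1 (2,2-dimethyl-1,3-dioxan-5-yl)methanol
Product: 2 2,2-dimethyl-1,3-dioxane-5-carbaldehyde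
Conditions: (COCl)2, DMSO, CH2Cl2, −78 °C; Et3N, −78 → −20 °C
Reagents that add atoms: none
Why: Swern oxidation of a primary alcohol; the low temperature keeps the α-branched β-alkoxy aldehyde from β-elimination.

Step 2
Reactants: 2 2,2-dimethyl-1,3-dioxane-5-carbaldehyde
Product: 3 5-ethenyl-2,2-dimethyl-1,3-dioxane
Conditions: Ph3PCH3Br, KN(SiMe3)2, THF, −78 → 0 °C
Reagents that add atoms: methyltriphenylphosphonium bromide, C[P+](c1ccccc1)(c2ccccc2)c3ccccc3.[Br-]
Why: Wittig methylenation with the unstabilised ylide; addition at low temperature outruns enolisation of the aldehyde.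

Step 3
Reactants: 4 3-(benzyloxy)propanoic acid; 5 (2R,5R)-2,5-dimethylpyrrolidine
Product: 7 3-(benzyloxy)-1-[(2R,5R)-2,5-dimethylpyrrolidin-1-yl]propan-1-one, via acid chloride 6 (not isolated)
Conditions: (COCl)2, DMF (cat.), CH2Cl2, 0 °C → rt; then 5, i-Pr2NEt, 0 °C → rt
Reagents that add atoms: none
Why: Acylation of a hindered secondary amine through the acid chloride; no stereocentre is formed and the auxiliary is carried unchanged.

Step 4
Reactants: 7 benzyloxypropanoyl dimethylpyrrolidine amide; 3 5-ethenyl-2,2-dimethyl-1,3-dioxane
Product: 11 (2R,3S)-2-[(benzyloxy)methyl]-3-(2,2-dimethyl-1,3-dioxan-5-yl)cyclobutan-1-one, via keteniminium triflate 8 (not isolated), via cyclobutaniminium triflate 9 (not isolated), via cis-cyclobutanone 10 (not isolated)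
Conditions: Tf2O, 2,4,6-collidine, ClCH2CH2Cl, −20 → 60 °C; then aq. NaHCO3, rt; then Et3N, CH2Cl2, rt
Reagents that add atoms: water, O
Why: Keteniminium (2+2) cycloaddition: Tf2O and collidine convert the amide into salt 8, the CH2 terminus of 3 attacks its central carbon (C7–C6) and the developing secondary cation closes onto the α-carbon (C9–C5), which fixes the 2,3-regiochemistry. The C2-symmetric pyrrolidine leaves one flank of the iminium open, so C5 is set as drawn; hydrolysis of 9 gives mainly the cis ketone 10. Et3N then epimerises the enolisable C9 to the more stable trans ketone without touching C5.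

Step 5
Reactants: 11 trans-cyclobutanone (2R,3S); 12 ethynylmagnesium bromide
Product: 13 (1R,2R,3S)-2-[(benzyloxy)methyl]-3-(2,2-dimethyl-1,3-dioxan-5-yl)-1-ethynylcyclobutan-1-ol
Conditions: 12 (0.5 M in THF), THF, −78 → 0 °C; then sat. aq. NH4Cl
Reagents that add atoms: none
Why: Grignard 1,2-addition to a strained, electrophilic ketone, expected mainly from the face anti to the neighbouring benzyloxymethyl group; the minor carbinol epimer is carried along because the centre is destroyed in step 6.

Step 6
Reactants: 13 ethynylcyclobutanol (1R,2R,3S)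
Product: 14 (3S,4R)-3-[(benzyloxy)methyl]-4-(2,2-dimethyl-1,3-dioxan-5-yl)-2-methylidenecyclopentan-1-one
Conditions: [(4-CF3C6H4)3P]AuCl (2 mol %), AgSbF6 (2 mol %), CH2Cl2, rt
Reagents that add atoms: none
Why: The cationic gold centre (monovalent gold, chloride removed by AgSbF6) binds the ethynyl group, and the ring bond C7–C9 anti to gold shifts to the internal alkyne carbon while the carbinol oxygen becomes the C7 carbonyl; protodeauration of the vinylgold leaves the exocyclic methylidene and frees the catalyst. The closest known reaction type is the gold-catalysed ring expansion of 1-alkynylcyclobutanols to 2-alkylidenecyclopentanones, a π-acid-triggered semipinacol shift. The five-membered ring arises by ring enlargement through a 1,2-alkyl shift, not by an exo or endo closure, and is driven by release of cyclobutane strain. No stereocentre is created: the carbinol centre disappears, so both epimers of 13 converge, C5 is untouched, and C9 migrates with retention, so the trans C5/C9 relation of 11 is carried into 14. The step needs migration of C9 in preference to C6; C9 is the more substituted carbon and supports the electron-deficient transition state better, an advantage the β-oxygen of the benzyloxymethyl group lessens but should not reverse. It also needs the methylidene ketone to stay out of the ring, since isomerisation would erase C9; neutral aprotic conditions, low loading and immediate use in step 7 serve this. In the main epimer of 13 the ether oxygen is trans to the alkyne and cannot compete as a nucleophile.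

Step 7
Reactants: 14 methylidene ketone (3S,4R)
Product: 16 (2R,3S,4R)-3-[(benzyloxy)methyl]-4-(2,2-dimethyl-1,3-dioxan-5-yl)-2-methylcyclopentan-1-one, via cis-methyl ketone 15 (not isolated)
Conditions: H2 (1 atm), (Ph3P)3RhCl (5 mol %), PhMe/EtOH, rt; then DBU (0.2 equiv), CH2Cl2, rt
Reagents that add atoms: none
Why: Homogeneous hydrogenation of the unhindered 1,1-disubstituted alkene spares the benzyl ether and the ketone and does not move the double bond. C8 is α to the ketone, so DBU equilibrates whatever epimer mixture forms to the all-trans ketone (thermodynamic control, as in other 2,3-dialkylcyclopentanones).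

Step 8
Reactants: 16 trans-methyl ketone (2R,3S,4R)
Product: 17 (1S,2R,3S,4R)-3-[(benzyloxy)methyl]-4-(2,2-dimethyl-1,3-dioxan-5-yl)-2-methylcyclopentan-1-ol
Conditions: LiBH(s-Bu)3, THF, −78 °C; then aq. NaOH, H2O2, 0 °C
Reagents that add atoms: none
Why: Bulky-hydride reduction: the reagent approaches anti to the α-methyl group and to the C5 substituent, as in 2,3-trans-disubstituted cyclopentanones of the prostanoid type, and gives the alcohol cis to the methyl group; this is the C7 epimer of what the target needs and is corrected in step 9.

Step 9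
Reactants: 17 cis-alcohol (1S,2R,3S,4R)
Product: 18 (1R,2R,3S,4R)-3-[(benzyloxy)methyl]-4-(2,2-dimethyl-1,3-dioxan-5-yl)-2-methylcyclopentyl benzoate
Conditions: PPh3, DIAD (i-PrO2CN=NCO2i-Pr), PhCO2H, THF, 0 °C → rt
Reagents that add atoms: benzoic acid, OC(=O)c1ccccc1
Why: Mitsunobu reaction: benzoate displaces the oxyphosphonium group in an SN2 step with clean inversion, which places O7 trans to the C8 methyl (7R). The benzoate then protects O7.

Step 10
Reactants: 18 benzyl ether benzoate
Product: 19 (1R,2R,3S,4R)-4-(2,2-dimethyl-1,3-dioxan-5-yl)-3-(hydroxymethyl)-2-methylcyclopentyl benzoate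
Conditions: H2 (1 atm), 10 % Pd/C, EtOAc, rt
Reagents that add atoms: none
Why: Hydrogenolysis of the benzyl ether; the benzoate and the acetonide are inert in neutral EtOAc and no alkene is present.

Step 11
Reactants: 19 primary alcohol
Product: 20 (1R,2R,3S,4S)-4-(2,2-dimethyl-1,3-dioxan-5-yl)-3-formyl-2-methylcyclopentyl benzoate
Conditions: TEMPO (10 mol %), PhI(OAc)2, CH2Cl2, rt
Reagents that add atoms: none
Why: Oxoammonium-mediated oxidation of a primary alcohol to the aldehyde without over-oxidation; the medium is not basic, so C9, now α to the aldehyde, is not epimerised.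

Step 12
Reactants: 20 aldehyde acetonide
Product: 21 (4R,4aS,6R,7R,7aS)-4-(hydroxymethyl)-1-methoxy-7-methyloctahydrocyclopenta[c]pyran-6-yl benzoate (mixture of C1 anomers)
Conditions: CSA (10 mol %), MeOH, rt, to equilibrium; Et3N quench
Reagents that add atoms: methanol, CO
Why: Acid-catalysed transacetalisation: methanol removes the acetonide and the aldehyde is taken up as a six-membered cyclic methyl acetal by one of the two freed arms. All steps are reversible, so the trans-fused chair with the outside arm equatorial is favoured, and that arm is C3; this sets C4. A bicyclic acetal using both arms cannot form on the trans-fused ring. Both anomers are used because C1 is reduced in step 14.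

Step 13
Reactants: 21 hydroxy acetal
Product: 22 [(4S,4aS,6R,7R,7aS)-6-(benzoyloxy)-1-methoxy-7-methyloctahydrocyclopenta[c]pyran-4-yl]methyl 2,2-dimethylpropanoate
Conditions: t-BuCOCl, pyridine, DMAP (cat.), CH2Cl2, 0 °C → rt
Reagents that add atoms: pivaloyl chloride, CC(C)(C)C(=O)Cl
Why: Acylation of the only free hydroxyl; a pivalate is chosen because it resists 1,3-migration to O11 in the next two steps.

Step 14
Reactants: 22 pivalate acetal
Product: 24 (1R,2R,3S,4R)-4-[(2S)-1-[(2,2-dimethylpropanoyl)oxy]-3-hydroxypropan-2-yl]-3-(hydroxymethyl)-2-methylcyclopentyl benzoate, via lactol 23 (not isolated)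
Conditions: p-TsOH·H2O (20 mol %), THF/H2O (3:1), 45 °C; then NaBH4, EtOH, 0 °C
Reagents that add atoms: water, O
Why: Acetal hydrolysis to the lactol, whose open hydroxy-aldehyde form is reduced by borohydride; both esters survive the cold, brief reduction, and C1 returns to the alcohol level with O1 and O11 free.

Step 15
Reactants: 24 diol
Product: 25 (1R,2R,3S,4R)-3-{[(tert-butyldimethylsilyl)oxy]methyl}-4-[(2R)-1-[(tert-butyldimethylsilyl)oxy]-3-[(2,2-dimethylpropanoyl)oxy]propan-2-yl]-2-methylcyclopentyl benzoate
Conditions: TBSCl, imidazole, DMF, rt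
Reagents that add atoms: tert-butyldimethylsilyl chloride, CC(C)(C)[Si](C)(C)Cl
Why: Silylation of the two primary alcohols; the change of the side-chain descriptor to R is a priority effect of silicon, not a change of configuration.

Step 16
Reactants: 25 bis-silyl ether diester
Product: 26 (1R,2R,3S,4R)-3-{[(tert-butyldimethylsilyl)oxy]methyl}-4-[(2R)-1-[(tert-butyldimethylsilyl)oxy]-3-hydroxypropan-2-yl]-2-methylcyclopentan-1-ol
Conditions: i-Bu2AlH (6 equiv), CH2Cl2, −78 → −20 °C; aq. potassium sodium tartrate
Reagents that add atoms: none
Why: Reductive cleavage of the benzoate and the pivalate at the acyl carbon; silyl ethers are inert, and the cold, non-basic aluminium alkoxide does not promote silyl migration from O11 to O3.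

Step 17
Reactants: 27 (E)-but-2-enal (crotonaldehyde)
Product: 29 (2Z)-2-bromobut-2-enal, via 2,3-dibromobutanal 28 (not isolated)
Conditions: Br2, CH2Cl2, 0 °C; then Et3N, 0 °C → rt
Reagents that add atoms: bromine, BrBr
Why: Bromination and E1cB loss of HBr through the acidic α-hydrogen; the conjugated product with CH3 trans to CHO is the more stable isomer.

Step 18
Reactants: 29 (2Z)-2-bromobut-2-enal
Product: 30 (2Z)-2-bromo-1,1-dimethoxybut-2-ene
Conditions: HC(OMe)3, MeOH, p-TsOH·H2O (cat.), rt
Reagents that add atoms: trimethyl orthoformate, COC(OC)OC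
Why: Acetalisation with an orthoester as water scavenger; the alkene geometry is untouched.

Step 19
Reactants: 30 (2Z)-2-bromo-1,1-dimethoxybut-2-ene
Product: 32 2-[(2E)-1,1-dimethoxybut-2-en-2-yl]-4,4,5,5-tetramethyl-1,3,2-dioxaborolane, via alkenyllithium 31 (not isolated)
Conditions: t-BuLi (2.0 equiv), Et2O, −78 °C; then i-PrOBpin, −78 °C → rt; H2O
Reagents that add atoms: 2-isopropoxy-4,4,5,5-tetramethyl-1,3,2-dioxaborolane, CC(C)OB1OC(C)(C)C(C)(C)O1
Why: Bromine–lithium exchange and borylation both proceed with retention at the sp2 carbon, so boron ends cis to CH3; the change from Z to E is a priority effect.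

Step 20
Reactants: 33 methyl acrylate; 34 4,4-diethoxybut-1-ene
Product: 35 methyl (2E)-5,5-diethoxypent-2-enoate
Conditions: 33 (3 equiv), second-generation Grubbs catalyst (H2IMes)(PCy3)Cl2Ru=CHPh (3 mol %), CH2Cl2, 40 °C
Reagents that add atoms: none
Why: Olefin cross-metathesis of a terminal alkene with an acrylate; the pairing is selective and gives the E enoate.

Step 21
Reactants: 32 alkenylboronate; 35 methyl (2E)-5,5-diethoxypent-2-enoate
Product: 36 methyl (3S,4E)-3-(2,2-diethoxyethyl)-4-(dimethoxymethyl)hex-4-enoate
Conditions: [Rh(OH)((R)-BINAP)]2 (3 mol % Rh), KOH (0.5 equiv), dioxane/H2O (10:1), 50 °C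
Reagents that add atoms: none
Why: Hayashi–Miyaura reaction: the alkenyl group passes from boron to monovalent rhodium, adds across the coordinated enoate with the face chosen by the bisphosphine, and the rhodium enolate is protonated by water. The new stereocentre is under catalyst control and the alkene geometry of 32 is retained.

Step 22
Reactants: 36 methyl ester
Product: 37 (3S,4E)-3-(2,2-diethoxyethyl)-4-(dimethoxymethyl)hex-4-enoic acid
Conditions: LiOH·H2O, THF/MeOH/H2O, rt; then aq. NaH2PO4 to pH 5, 0 °C
Reagents that add atoms: lithium hydroxide, [Li+].[OH-]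
Why: Saponification; acetals are stable to base, and the buffered cold acidification frees the acid without hydrolysing them.

Step 23
Reactants: 26 diol (O3 and O7 free); 37 acetal-protected (S)-acid
Product: 38 (1R,2R,3S,4R)-3-{[(tert-butyldimethylsilyl)oxy]methyl}-4-[(2R)-1-[(tert-butyldimethylsilyl)oxy]-3-{[(3S,4E)-3-(2,2-diethoxyethyl)-4-(dimethoxymethyl)hex-4-enoyl]oxy}propan-2-yl]-2-methylcyclopentyl (3S,4E)-3-(2,2-diethoxyethyl)-4-(dimethoxymethyl)hex-4-enoate
Conditions: 37 (2.6 equiv), EDC·HCl, DMAP, CH2Cl2, 0 °C → rt
Reagents that add atoms: none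
Why: Steglich esterification of the primary O3 and the secondary O7 hydroxyls in one operation; the acid has no α-stereocentre, so activation cannot erode its configuration.

Step 24
Reactants: 38 fully protected bis-ester
Product: 39 (1R,2R,3S,4R)-4-[(2S)-1-{[(3S,4E)-4-formyl-3-(2-oxoethyl)hex-4-enoyl]oxy}-3-hydroxypropan-2-yl]-3-(hydroxymethyl)-2-methylcyclopentyl (3S,4E)-4-formyl-3-(2-oxoethyl)hex-4-enoate
Conditions: 1 M HCl (aq)/THF (1:3), 0 °C → rt
Reagents that add atoms: water, O
Why: Acid hydrolysis of the four acetals and of the two primary silyl ethers in one operation; the E-enal is the stable geometry, and acidic conditions are chosen because base would move the O3 acyl group to O11.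

## Compound list

Changes of CIP descriptor between related compounds (for example at C4 in 21, 22, 25 and 26, or at C5 in 20) come from changed substituent priorities; the spatial arrangement is that of the target throughout.

1 | (2,2-dimethyl-1,3-dioxan-5-yl)methanol | CC1(C)OCC(CO)CO1 | starting material
2 | 2,2-dimethyl-1,3-dioxane-5-carbaldehyde | CC1(C)OCC(C=O)CO1 | intermediate
3 | 5-ethenyl-2,2-dimethyl-1,3-dioxane | CC1(C)OCC(C=C)CO1 | intermediate
4 | 3-(benzyloxy)propanoic acid | OC(=O)CCOCc1ccccc1 | starting material
5 | (2R,5R)-2,5-dimethylpyrrolidine | C[C@@H]1CC[C@@H](C)N1 | starting material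
6 | 3-(benzyloxy)propanoyl chloride | ClC(=O)CCOCc1ccccc1 | intermediate (not isolated)
7 | 3-(benzyloxy)-1-[(2R,5R)-2,5-dimethylpyrrolidin-1-yl]propan-1-one | O=C(CCOCc1ccccc1)N2[C@H](C)CC[C@H]2C | intermediate
8 | (2R,5R)-1-[3-(benzyloxy)prop-1-en-1-ylidene]-2,5-dimethylpyrrolidin-1-ium trifluoromethanesulfonate | C[C@@H]1CC[C@@H](C)[N+]1=C=CCOCc2ccccc2.[O-]S(=O)(=O)C(F)(F)F | intermediate (not isolated)
9 | (2R,5R)-1-[(2R,3R)-2-[(benzyloxy)methyl]-3-(2,2-dimethyl-1,3-dioxan-5-yl)cyclobutylidene]-2,5-dimethylpyrrolidin-1-ium trifluoromethanesulfonate (ring substituents cis) | C[C@@H]1CC[C@@H](C)[N+]1=C2C[C@@H](C3COC(C)(C)OC3)[C@H]2COCc4ccccc4.[O-]S(=O)(=O)C(F)(F)F | intermediate (not isolated)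
10 | (2S,3S)-2-[(benzyloxy)methyl]-3-(2,2-dimethyl-1,3-dioxan-5-yl)cyclobutan-1-one (cis) | CC1(C)OCC(CO1)[C@@H]2CC(=O)[C@@H]2COCc3ccccc3 | intermediate (not isolated)
11 | (2R,3S)-2-[(benzyloxy)methyl]-3-(2,2-dimethyl-1,3-dioxan-5-yl)cyclobutan-1-one (trans) | CC1(C)OCC(CO1)[C@@H]2CC(=O)[C@H]2COCc3ccccc3 | intermediate
12 | ethynylmagnesium bromide | C#C[Mg]Br | starting material
13 | (1R,2R,3S)-2-[(benzyloxy)methyl]-3-(2,2-dimethyl-1,3-dioxan-5-yl)-1-ethynylcyclobutan-1-ol (hydroxyl cis to the benzyloxymethyl group) | CC1(C)OCC(CO1)[C@@H]2C[C@](O)(C#C)[C@H]2COCc3ccccc3 | intermediate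
14 | (3S,4R)-3-[(benzyloxy)methyl]-4-(2,2-dimethyl-1,3-dioxan-5-yl)-2-methylidenecyclopentan-1-one | CC1(C)OCC(CO1)[C@@H]2CC(=O)C(=C)[C@H]2COCc3ccccc3 | intermediate
15 | (2S,3S,4R)-3-[(benzyloxy)methyl]-4-(2,2-dimethyl-1,3-dioxan-5-yl)-2-methylcyclopentan-1-one (methyl cis to C9 substituent) | CC1(C)OCC(CO1)[C@@H]2CC(=O)[C@@H](C)[C@H]2COCc3ccccc3 | intermediate (not isolated)
16 | (2R,3S,4R)-3-[(benzyloxy)methyl]-4-(2,2-dimethyl-1,3-dioxan-5-yl)-2-methylcyclopentan-1-one | CC1(C)OCC(CO1)[C@@H]2CC(=O)[C@H](C)[C@H]2COCc3ccccc3 | intermediate
17 | (1S,2R,3S,4R)-3-[(benzyloxy)methyl]-4-(2,2-dimethyl-1,3-dioxan-5-yl)-2-methylcyclopentan-1-ol | CC1(C)OCC(CO1)[C@@H]2C[C@H](O)[C@H](C)[C@H]2COCc3ccccc3 | intermediate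
18 | (1R,2R,3S,4R)-3-[(benzyloxy)methyl]-4-(2,2-dimethyl-1,3-dioxan-5-yl)-2-methylcyclopentyl benzoate | CC1(C)OCC(CO1)[C@@H]2C[C@@H](OC(=O)c3ccccc3)[C@H](C)[C@H]2COCc4ccccc4 | intermediate
19 | (1R,2R,3S,4R)-4-(2,2-dimethyl-1,3-dioxan-5-yl)-3-(hydroxymethyl)-2-methylcyclopentyl benzoate | CC1(C)OCC(CO1)[C@@H]2C[C@@H](OC(=O)c3ccccc3)[C@H](C)[C@H]2CO | intermediate
20 | (1R,2R,3S,4S)-4-(2,2-dimethyl-1,3-dioxan-5-yl)-3-formyl-2-methylcyclopentyl benzoate | CC1(C)OCC(CO1)[C@@H]2C[C@@H](OC(=O)c3ccccc3)[C@H](C)[C@H]2C=O | intermediate
21 | (4R,4aS,6R,7R,7aS)-4-(hydroxymethyl)-1-methoxy-7-methyloctahydrocyclopenta[c]pyran-6-yl benzoate (C1 anomers, C1 left open in the SMILES) | OC[C@@H]1COC(OC)[C@H]2[C@H]1C[C@@H](OC(=O)c3ccccc3)[C@@H]2C | intermediate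
22 | [(4S,4aS,6R,7R,7aS)-6-(benzoyloxy)-1-methoxy-7-methyloctahydrocyclopenta[c]pyran-4-yl]methyl 2,2-dimethylpropanoate (C1 anomers) | CC(C)(C)C(=O)OC[C@@H]1COC(OC)[C@H]2[C@H]1C[C@@H](OC(=O)c3ccccc3)[C@@H]2C | intermediate
23 | [(4S,4aS,6R,7R,7aS)-6-(benzoyloxy)-1-hydroxy-7-methyloctahydrocyclopenta[c]pyran-4-yl]methyl 2,2-dimethylpropanoate (C1 anomers) | CC(C)(C)C(=O)OC[C@@H]1COC(O)[C@H]2[C@H]1C[C@@H](OC(=O)c3ccccc3)[C@@H]2C | intermediate (not isolated)
24 | (1R,2R,3S,4R)-4-[(2S)-1-[(2,2-dimethylpropanoyl)oxy]-3-hydroxypropan-2-yl]-3-(hydroxymethyl)-2-methylcyclopentyl benzoate | CC(C)(C)C(=O)OC[C@H](CO)[C@@H]1C[C@@H](OC(=O)c2ccccc2)[C@H](C)[C@H]1CO | intermediate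
25 | (1R,2R,3S,4R)-3-{[(tert-butyldimethylsilyl)oxy]methyl}-4-[(2R)-1-[(tert-butyldimethylsilyl)oxy]-3-[(2,2-dimethylpropanoyl)oxy]propan-2-yl]-2-methylcyclopentyl benzoate | CC(C)(C)C(=O)OC[C@H](CO[Si](C)(C)C(C)(C)C)[C@@H]1C[C@@H](OC(=O)c2ccccc2)[C@H](C)[C@H]1CO[Si](C)(C)C(C)(C)C | intermediate
26 | (1R,2R,3S,4R)-3-{[(tert-butyldimethylsilyl)oxy]methyl}-4-[(2R)-1-[(tert-butyldimethylsilyl)oxy]-3-hydroxypropan-2-yl]-2-methylcyclopentan-1-ol | OC[C@H](CO[Si](C)(C)C(C)(C)C)[C@@H]1C[C@@H](O)[C@H](C)[C@H]1CO[Si](C)(C)C(C)(C)C | intermediate
27 | (2E)-but-2-enal (crotonaldehyde) | C/C=C/C=O | starting material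
28 | 2,3-dibromobutanal (racemic; both centres are lost in the elimination) | CC(Br)C(Br)C=O | intermediate (not isolated)
29 | (2Z)-2-bromobut-2-enal | C/C=C(/C=O)Br | intermediate
30 | (2Z)-2-bromo-1,1-dimethoxybut-2-ene | C/C=C(/C(OC)OC)Br | intermediate
31 | [(2E)-1,1-dimethoxybut-2-en-2-yl]lithium | C/C=C(/C(OC)OC)[Li] | intermediate (not isolated)
32 | 2-[(2E)-1,1-dimethoxybut-2-en-2-yl]-4,4,5,5-tetramethyl-1,3,2-dioxaborolane | C/C=C(/C(OC)OC)B1OC(C)(C)C(C)(C)O1 | intermediate
33 | methyl acrylate | C=CC(=O)OC | starting material
34 | 4,4-diethoxybut-1-ene | C=CCC(OCC)OCC | starting material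
35 | methyl (2E)-5,5-diethoxypent-2-enoate | COC(=O)/C=C/CC(OCC)OCC | intermediate
36 | methyl (3S,4E)-3-(2,2-diethoxyethyl)-4-(dimethoxymethyl)hex-4-enoate | C/C=C(/C(OC)OC)[C@@H](CC(OCC)OCC)CC(=O)OC | intermediate
37 | (3S,4E)-3-(2,2-diethoxyethyl)-4-(dimethoxymethyl)hex-4-enoic acid | C/C=C(/C(OC)OC)[C@@H](CC(OCC)OCC)CC(=O)O | intermediate
38 | (1R,2R,3S,4R)-3-{[(tert-butyldimethylsilyl)oxy]methyl}-4-[(2R)-1-[(tert-butyldimethylsilyl)oxy]-3-{[(3S,4E)-3-(2,2-diethoxyethyl)-4-(dimethoxymethyl)hex-4-enoyl]oxy}propan-2-yl]-2-methylcyclopentyl (3S,4E)-3-(2,2-diethoxyethyl)-4-(dimethoxymethyl)hex-4-enoate | C/C=C(/C(OC)OC)[C@@H](CC(OCC)OCC)CC(=O)OC[C@H](CO[Si](C)(C)C(C)(C)C)[C@@H]1C[C@@H](OC(=O)C[C@H](CC(OCC)OCC)/C(C(OC)OC)=C\C)[C@H](C)[C@H]1CO[Si](C)(C)C(C)(C)C | intermediate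
39 | (1R,2R,3S,4R)-4-[(2S)-1-{[(3S,4E)-4-formyl-3-(2-oxoethyl)hex-4-enoyl]oxy}-3-hydroxypropan-2-yl]-3-(hydroxymethyl)-2-methylcyclopentyl (3S,4E)-4-formyl-3-(2-oxoethyl)hex-4-enoate (CNP0192766.1) | C/C=C(/C=O)[C@@H](CC=O)CC(=O)OC[C@H](CO)[C@@H]1C[C@@H](OC(=O)C[C@H](CC=O)/C(C=O)=C\C)[C@H](C)[C@H]1CO | target

## Step count and least certain steps

Total step count: 24. Longest linear sequence: 17 steps (1, 2, 4–16, 23, 24); the acid 37 is made in a six-step branch (17–22) and the amide 7 in one step (3).

**Step 6 (key step).** What may go wrong: migration of C6 instead of C9; isomerisation of the methylidene ketone into the ring, which would erase C9; Meyer–Schuster rearrangement or hydration of the propargylic alcohol; loss of the acetonide through traces of strong acid from the silver salt. The cause in each case is that the cationic alkyne complex has more than one outlet and the product is an acid-sensitive exocyclic enone. Fallback, from 11 and back to the route at 14: addition of vinylmagnesium bromide to 11 gives (1S,2R,3S)-2-[(benzyloxy)methyl]-3-(2,2-dimethyl-1,3-dioxan-5-yl)-1-ethenylcyclobutan-1-ol F1. Hydroxyl-directed epoxidation with VO(acac)2 and t-BuOOH gives the epoxy alcohol F2. A mild Lewis acid (Yb(OTf)3, CH2Cl2) triggers the epoxy-alcohol semipinacol shift, in which the ring bond anti to the breaking C–O bond moves to the inner epoxide carbon and gives the 2-(hydroxymethyl)cyclopentanone F3. Mesylation with Et3N and elimination in the same flask then gives 14. This path uses no alkyne and no π-acid, and the β-hydroxy ketone F3 can be purified before the sensitive enone is made.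

**Step 4.** What may go wrong: incomplete facial discrimination by the auxiliary; formation of some trans adduct in the kinetic cycloaddition, which after epimerisation at C9 belongs to the enantiomeric series and lowers the ee; cleavage of the acetonide by triflic species; oligomerisation of the alkene. The sense of induction is also only assigned from a model. Fallback, from 3 and back at 11: (2+2) cycloaddition of 3 with dichloroketene (Cl3CCOCl, Zn–Cu couple) gives 2,2-dichloro-3-(2,2-dimethyl-1,3-dioxan-5-yl)cyclobutan-1-one F4. Dechlorination with Zn and NH4Cl in MeOH gives the achiral 3-(2,2-dimethyl-1,3-dioxan-5-yl)cyclobutan-1-one F5. Enantiotopic deprotonation with C2-symmetric lithium bis(1-phenylethyl)amide (the enantiomer that furnishes the S enol ether) in the presence of Et3SiCl gives triethyl{[(3S)-3-(2,2-dimethyl-1,3-dioxan-5-yl)cyclobut-1-en-1-yl]oxy}silane F6. ZnBr2-catalysed alkylation with benzyl chloromethyl ether, anti to the ring substituent, gives 11.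

**Step 12.** What may go wrong: too small a thermodynamic preference between the two arms, giving a mixture of C4 epimers; slow epimerisation at C9 through the enol of the aldehyde before it is captured. The preference rests only on the equatorial versus axial placement of one hydroxymethyl group. Fallback, from 20 and back at 23: Pinnick oxidation (NaClO2, NaH2PO4, 2-methylbut-2-ene) gives (1S,2R,3R,5S)-3-(benzoyloxy)-5-(2,2-dimethyl-1,3-dioxan-5-yl)-2-methylcyclopentane-1-carboxylic acid F7. p-TsOH in wet CH2Cl2 removes the acetonide and closes the δ-lactone; acid-catalysed translactonisation between the two arms funnels the material into (4R,4aS,6R,7R,7aS)-4-(hydroxymethyl)-7-methyl-1-oxooctahydrocyclopenta[c]pyran-6-yl benzoate F8, a single compound without anomers that can be crystallised. Pivaloylation gives [(4S,4aS,6R,7R,7aS)-6-(benzoyloxy)-7-methyl-1-oxooctahydrocyclopenta[c]pyran-4-yl]methyl 2,2-dimethylpropanoate F9, and disiamylborane, which reduces lactones but not esters, gives lactol 23 for the borohydride stage of step 14.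

**Step 21.** What may go wrong: slow transfer of the α-branched, acetal-bearing alkenyl group from boron to rhodium, so that protodeboronation wins; modest enantioselectivity for an acyclic enoate; the wrong sense of induction if the binding premise fails. Fallback, from 35 and back at 37: LiOH hydrolysis of 35 gives (2E)-5,5-diethoxypent-2-enoic acid F10. Its pivalic mixed anhydride acylates lithiated (R)-4-phenyloxazolidin-2-one to give (4R)-3-[(2E)-5,5-diethoxypent-2-enoyl]-4-phenyl-1,3-oxazolidin-2-one F11. The alkenyllithium 31, made from 30 as in step 19 and converted with CuBr·SMe2 into the cuprate, adds to the chelated s-cis imide anti to the phenyl group and gives (4R)-3-[(3S,4E)-3-(2,2-diethoxyethyl)-4-(dimethoxymethyl)hex-4-enoyl]-4-phenyl-1,3-oxazolidin-2-one F12. LiOH/H2O2 then releases acid 37 and the auxiliary.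

**Step 24.** What may go wrong: acid-promoted shift of the O3 acyl group to O11 (loss of C4 integrity) if desilylation needs long exposure; hemiacetal, hydrate or aldol formation among four free aldehydes and two free alcohols; incomplete removal of one silyl group. One set of conditions has to serve two kinds of protecting group. Fallback, from 38 and back at 39: buffered HF·pyridine in THF/pyridine removes only the silyl groups and gives the tetra-acetal diol (1R,2R,3S,4R)-4-[(2S)-1-{[(3S,4E)-3-(2,2-diethoxyethyl)-4-(dimethoxymethyl)hex-4-enoyl]oxy}-3-hydroxypropan-2-yl]-3-(hydroxymethyl)-2-methylcyclopentyl (3S,4E)-3-(2,2-diethoxyethyl)-4-(dimethoxymethyl)hex-4-enoate F13, which can be purified. The acetals are then hydrolysed separately under the mildest conditions that serve (LiBF4 in wet MeCN), giving 39.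

## Further compounds

F1 | step 6 | (1S,2R,3S)-2-[(benzyloxy)methyl]-3-(2,2-dimethyl-1,3-dioxan-5-yl)-1-ethenylcyclobutan-1-ol | CC1(C)OCC(CO1)[C@@H]2C[C@](O)(C=C)[C@H]2COCc3ccccc3
F2 | step 6 | (2R,3S)-2-[(benzyloxy)methyl]-3-(2,2-dimethyl-1,3-dioxan-5-yl)-1-(oxiran-2-yl)cyclobutan-1-ol (carbinol as in F1, epoxide carbon as a mixture) | CC1(C)OCC(CO1)[C@@H]2C[C@](O)(C3CO3)[C@H]2COCc4ccccc4
F3 | step 6 | (3S,4R)-3-[(benzyloxy)methyl]-4-(2,2-dimethyl-1,3-dioxan-5-yl)-2-(hydroxymethyl)cyclopentan-1-one (C2 as a mixture) | CC1(C)OCC(CO1)[C@@H]2CC(=O)C(CO)[C@H]2COCc3ccccc3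
F4 | step 4 | 2,2-dichloro-3-(2,2-dimethyl-1,3-dioxan-5-yl)cyclobutan-1-one (racemic) | CC1(C)OCC(CO1)C2CC(=O)C2(Cl)Cl
F5 | step 4 | 3-(2,2-dimethyl-1,3-dioxan-5-yl)cyclobutan-1-one | CC1(C)OCC(CO1)C2CC(=O)C2
F6 | step 4 | triethyl{[(3S)-3-(2,2-dimethyl-1,3-dioxan-5-yl)cyclobut-1-en-1-yl]oxy}silane | CC1(C)OCC(CO1)[C@@H]2CC(O[Si](CC)(CC)CC)=C2
F7 | step 12 | (1S,2R,3R,5S)-3-(benzoyloxy)-5-(2,2-dimethyl-1,3-dioxan-5-yl)-2-methylcyclopentane-1-carboxylic acid | CC1(C)OCC(CO1)[C@@H]2C[C@@H](OC(=O)c3ccccc3)[C@H](C)[C@H]2C(=O)O
F8 | step 12 | (4R,4aS,6R,7R,7aS)-4-(hydroxymethyl)-7-methyl-1-oxooctahydrocyclopenta[c]pyran-6-yl benzoate | OC[C@@H]1COC(=O)[C@H]2[C@H]1C[C@@H](OC(=O)c3ccccc3)[C@@H]2C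
F9 | step 12 | [(4S,4aS,6R,7R,7aS)-6-(benzoyloxy)-7-methyl-1-oxooctahydrocyclopenta[c]pyran-4-yl]methyl 2,2-dimethylpropanoate | CC(C)(C)C(=O)OC[C@@H]1COC(=O)[C@H]2[C@H]1C[C@@H](OC(=O)c3ccccc3)[C@@H]2C
F10 | step 21 | (2E)-5,5-diethoxypent-2-enoic acid | OC(=O)/C=C/CC(OCC)OCC
F11 | step 21 | (4R)-3-[(2E)-5,5-diethoxypent-2-enoyl]-4-phenyl-1,3-oxazolidin-2-one | CCOC(OCC)C/C=C/C(=O)N1[C@H](c2ccccc2)COC1=O
F12 | step 21 | (4R)-3-[(3S,4E)-3-(2,2-diethoxyethyl)-4-(dimethoxymethyl)hex-4-enoyl]-4-phenyl-1,3-oxazolidin-2-one | C/C=C(/C(OC)OC)[C@@H](CC(OCC)OCC)CC(=O)N1[C@H](c2ccccc2)COC1=O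
F13 | step 24 | (1R,2R,3S,4R)-4-[(2S)-1-{[(3S,4E)-3-(2,2-diethoxyethyl)-4-(dimethoxymethyl)hex-4-enoyl]oxy}-3-hydroxypropan-2-yl]-3-(hydroxymethyl)-2-methylcyclopentyl (3S,4E)-3-(2,2-diethoxyethyl)-4-(dimethoxymethyl)hex-4-enoate | C/C=C(/C(OC)OC)[C@@H](CC(OCC)OCC)CC(=O)OC[C@H](CO)[C@@H]1C[C@@H](OC(=O)C[C@H](CC(OCC)OCC)/C(C(OC)OC)=C\C)[C@H](C)[C@H]1CO
A1 | alternative 1 | bis[(2E)-5,5-dimethoxypent-2-enoate] of diol 26 (O1 and O11 as tert-butyldimethylsilyl ethers) | COC(OC)C/C=C/C(=O)OC[C@H](CO[Si](C)(C)C(C)(C)C)[C@@H]1C[C@@H](OC(=O)/C=C/CC(OC)OC)[C@H](C)[C@H]1CO[Si](C)(C)C(C)(C)C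
A2 | alternative 1 | protected target with O1 and O11 as tert-butyldimethylsilyl ethers and four dimethyl acetals | C/C=C(/C(OC)OC)[C@@H](CC(OC)OC)CC(=O)OC[C@H](CO[Si](C)(C)C(C)(C)C)[C@@H]1C[C@@H](OC(=O)C[C@H](CC(OC)OC)/C(C(OC)OC)=C\C)[C@H](C)[C@H]1CO[Si](C)(C)C(C)(C)C
A3 | alternative 2 | 1-({(2R)-2-ethenyl-3-[(1-ethoxybut-2-yn-1-yl)oxy]propoxy}methyl)-4-methoxybenzene (acetal carbon as a mixture) | CCOC(C#CC)OC[C@@H](COCc1ccc(OC)cc1)C=C
A4 | alternative 2 | 1-ethoxy-4-{[(4-methoxybenzyl)oxy]methyl}-7-methyl-3,4,4a,5-tetrahydrocyclopenta[c]pyran-6(1H)-one, configuration as in the SMILES | CCO[C@@H]1OC[C@@H](COCc2ccc(OC)cc2)[C@@H]3CC(=O)C(C)=C13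
A5 | alternative 3 | (4R)-4-[(tert-butyldimethylsilyl)oxy]cyclopent-2-en-1-one | O=C1C=C[C@H](O[Si](C)(C)C(C)(C)C)C1
A6 | alternative 3 | {[dimethyl(propan-2-yloxy)silyl]methyl}magnesium chloride | CC(C)O[Si](C)(C)C[Mg]Cl
A7 | alternative 3 | all-trans 4-[(tert-butyldimethylsilyl)oxy]-3-{[dimethyl(propan-2-yloxy)silyl]methyl}-2-methylcyclopentan-1-one | CC(C)(C)[Si](C)(C)O[C@@H]1CC(=O)[C@H](C)[C@H]1C[Si](C)(C)OC(C)C
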